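**Plan**
1. Eudesmane numbering is used: C4 is the carbinol carbon (bears C15H3), C5/C10 are the ring fusion (C14H3 on C10), C6 is the acyloxy carbon, C7 bears the isopropyl group, and β is the face of C14. The retrosynthesis cuts the cinnamate C=C (HWE) and the O6–acyl bond. It takes C6–OH back to the ketone and then to its C6=C7 enol ether, cuts C5–C10 and C8–C9 together, and finally cuts C6–C7.
2. Enabling feature: ring B (C5–C10) carries its oxygen on C6, between C5–H and the isopropyl-bearing C7. It is therefore the cyclohexene retron of a 2-oxy-diene C5=C6(O)–C7(iPr)=C8 and the alkene C9=C10. O4 and O6 are 1,3-syn-diaxial across C4–C5–C6, so one silicon atom can tie them into a temporary 1,3,2-dioxasiline ring that contains C5=C6.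
3. Helpers: an iPr2Si bridge fixes the diene geometry and face and is removed with fluoride. A formyl group on C9 (E-enal) activates and polarises C9=C10 and is removed by decarbonylation.
4. Forward order: a symmetric C11 chain is made from hepta-1,6-diyne and desymmetrised, C4 is set, C6–C7 is joined, and both ends are oxidised. The silicon bridge is installed and rings A and B then close in one intramolecular Diels–Alder step. The helpers are removed, C6 is reduced and the ester is built.
5. Stereochemistry: C4 comes from a Sharpless epoxidation, the only external source of chirality. C5 and C10 are relayed from C4 in the cycloaddition. C7 is set by axial protonation and C6 by α-face hydride attack, both steered by the trans-decalin with its axial C14 methyl. The E-cinnamate comes from the HWE reaction.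

Key step: step 10

Remark: 2-bromo-3-methylbut-1-ene is taken as a purchasable building block.

**Step 1**
Reactants: 1 hepta-1,6-diyne
Product: 4 (2E,7E)-3,7-dimethylnona-2,7-diene-1,9-diol, via bis(alkenyl)alane 2 (not isolated), via dilithium bis(alanate) 3 (not isolated)
Conditions: Me3Al (5 equiv), Cp2ZrCl2 (0.4 equiv), CH2Cl2, 0 °C → rt; volatiles off; n-BuLi, THF/hexane, −78 → 0 °C; (CH2O)n, rt
Reagents that add atoms: trimethylaluminium, C[Al](C)C; paraformaldehyde (as formaldehyde), C=O; n-butyllithium, [Li]CCCC (stays only in intermediate 3)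
Why: Negishi Zr-catalysed syn-carboalumination places CH3 on the internal and Al on the terminal carbon of each alkyne, and hydroxymethylation of the alanate proceeds with retention, so both trisubstituted alkenes should be E.

**Step 2**
Reactants: 4 (2E,7E)-3,7-dimethylnona-2,7-diene-1,9-diol
Product: 5 (2E,7E)-9-[(tert-butyldimethylsilyl)oxy]-3,7-dimethylnona-2,7-dien-1-ol
Conditions: NaH (1.0 equiv), THF, rt; TBSCl (1.0 equiv)
Reagents that add atoms: tert-butyldimethylsilyl chloride, CC(C)(C)[Si](C)(C)Cl
Why: O-silylation of the monosodium alkoxide of a symmetric diol should favour the mono-ether and so tell the two identical ends apart; no stereocenter is involved.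

**Step 3**
Reactants: 5 mono-TBS ether
Product: 6 [(2S,3S)-3-{(4E)-6-[(tert-butyldimethylsilyl)oxy]-4-methylhex-4-en-1-yl}-3-methyloxiran-2-yl]methanol
Conditions: Ti(OiPr)4 (cat.), L-(+)-diethyl tartrate (cat.), t-BuOOH, 4 Å MS, CH2Cl2, −20 °C
Reagents that add atoms: tert-butyl hydroperoxide, CC(C)(C)OO
Why: In the Katsuki–Sharpless asymmetric epoxidation only the alkene with the free allylic OH binds to titanium, and L-(+)-tartrate should deliver oxygen to the face that gives the (2S,3S)-epoxide, which sets C4 as S.

**Step 4**
Reactants: 6 epoxy alcohol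
Product: 7 (3S,7E)-9-[(tert-butyldimethylsilyl)oxy]-3,7-dimethylnon-7-ene-1,3-diol
Conditions: Red-Al, THF, 0 °C → rt; Rochelle salt work-up
Reagents that add atoms: none
Why: Hydroxyl-directed Red-Al opening of a 2,3-epoxy alcohol delivers hydride from the aluminium alkoxide to C5 (C-2 of the epoxy alcohol), and the C4–O bond is not touched, so C4 keeps its configuration.

**Step 5**
Reactants: 7 1,3-diol
Product: 8 (3S,7E)-9-[(tert-butyldimethylsilyl)oxy]-3-hydroxy-3,7-dimethylnon-7-enal
Conditions: TEMPO (cat.), PhI(OAc)2, CH2Cl2, rt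
Reagents that add atoms: none
Why: Oxoammonium (TEMPO/PhI(OAc)2) oxidation takes the primary alcohol to the aldehyde and cannot oxidise the tertiary C4–OH; the neutral medium should spare the silyl ether and the β-hydroxy aldehyde.

**Step 6**
Reactants: 8 β-hydroxy aldehyde; 9 2-bromo-3-methylbut-1-ene
Product: 11 (5S,9E)-11-[(tert-butyldimethylsilyl)oxy]-5,9-dimethyl-2-(propan-2-yl)undeca-1,9-diene-3,5-diol (both C3 epimers), via alkenylchromium(III) species 10 (not isolated)
Conditions: CrCl2 (4 equiv), NiCl2 (cat.), DMF, rt
Reagents that add atoms: chromium(II) chloride, Cl[Cr]Cl (stays only in intermediate 10)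
Why: The Nozaki–Hiyama–Kishi coupling joins C6–C7 under non-basic conditions that tolerate the free tertiary OH and avoid retro-aldol cleavage; the new carbinol center is not controlled and is erased in step 8.

**Step 7**
Reactants: 11 silyl ether diol
Product: 12 (2E,7S)-3,7-dimethyl-10-(propan-2-yl)undeca-2,10-diene-1,7,9-triol (both C9 epimers)
Conditions: TBAF, THF, 0 °C → rt
Reagents that add atoms: none
Why: Fluoride-mediated silyl ether cleavage is carried out at the triol stage, where no base-sensitive carbonyl group is present.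

**Step 8**
Reactants: 12 triol
Product: 13 (2E,7S)-7-hydroxy-3,7-dimethyl-9-oxo-10-(propan-2-yl)undeca-2,10-dienal
Conditions: Dess–Martin periodinane (2.5 equiv), pyridine, CH2Cl2, 0 °C → rt
Reagents that add atoms: none
Why: One Dess–Martin oxidation converts the primary allylic alcohol into the E-enal (dienophile) and the secondary allylic alcohol into the vinyl ketone (diene precursor), while the tertiary OH cannot react.

**Step 9**
Reactants: 13 hydroxy keto enal
Product: 15 (2E)-6-[(4S)-4-methyl-6-(3-methylbut-1-en-2-yl)-2,2-di(propan-2-yl)-4H-1,3,2-dioxasilin-4-yl]-3-methylhex-2-enal, via alkoxysilyl triflate 14 (not isolated)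
Conditions: iPr2Si(OTf)2 (1.05 equiv), 2,6-lutidine, CH2Cl2, −78 → 0 °C; then Et3N, 0 °C
Reagents that add atoms: diisopropylsilyl bis(trifluoromethanesulfonate), CC(C)[Si](OS(=O)(=O)C(F)(F)F)(OS(=O)(=O)C(F)(F)F)C(C)C
Why: O-silylation of the C4–OH is followed by intramolecular soft enolisation (silyl triflate/amine enol silylation) of the C6 ketone, whose only α-hydrogens are on C5; ring closure forces C4 cis to O6, and the near-stoichiometric reagent should leave the enal alone.

**Step 10**
Reactants: 15 dioxasiline triene
Product: 16 4β,6-(diisopropylsilanediyldioxy)-5αH-eudesm-6-ene-9β-carbaldehyde (trans-decalin, 10β-CH3, 4α-CH3)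
Conditions: PhMe (0.01 M), BHT (cat.), sealed tube, 130 °C
Reagents that add atoms: none
Why: The step is a thermal, concerted but asynchronous normal-demand [4+2] cycloaddition (type 1 intramolecular Diels–Alder reaction of a 2-silyloxydiene with an E-enal, closest to the IMDA of terminally activated 1,7,9-decatrienes), in which the nucleophilic diene terminus C5 bonds to the electrophilic β-carbon C10 and C8 bonds to C9, so the polarities of both partners are matched. Ring B (C5–C6–C7–C8–C9–C10) closes as the cyclohexene of the cycloaddition, and ring A (C1–C5, C10) closes as the fused six-membered ring spanned by the four-atom tether C4–C3–C2–C1 in a chair-like array. For C5, the dioxasiline holds O4 in the diene plane, so C3 and the C15 methyl stand on opposite faces and the tethered dienophile can reach only the face that bears C3, which places H5 anti to O4 as in the target. For C10, the endo mode (formyl and C14 methyl under the diene, tether exo) gives the trans ring fusion, whereas the exo mode is penalised because its chair would put the C14 and C15 methyl groups syn-diaxial; C9 follows from suprafacial addition to the E alkene (CHO cis to C14) and is deleted in step 11. The step needs periselectivity over the hetero-Diels–Alder mode of the enal (O and C10 onto C6=C5) and over 1,2-attack on the formyl group, and this should be secured by the absence of a Lewis acid, by the eight-membered ring that 1,2-attack would demand and by the irreversible formation of two C–C bonds. The ring also fixes the C5=C6 geometry (C4 trans to C7), the only geometry from which the fused adduct can form.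

**Step 11**
Reactants: 16 Diels–Alder adduct
Product: 17 4β,6-(diisopropylsilanediyldioxy)-5αH-eudesm-6-ene
Conditions: RhCl(PPh3)3 (1.1 equiv), xylenes, 140 °C
Reagents that add atoms: none
Why: Tsuji–Wilkinson decarbonylation (oxidative addition into the formyl C–H, CO extrusion, reductive elimination) removes the activating carbon under neutral conditions that the tetrasubstituted silyl enol ether should survive, and C9 becomes CH2.

**Step 12**
Reactants: 17 silylene enol ether
Product: 18 4β-hydroxy-5αH,7αH-eudesman-6-one (7β-isopropyl)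
Conditions: HF·pyridine, pyridine, THF, 0 °C → rt
Reagents that add atoms: none
Why: Fluoride cleaves both Si–O bonds, and the liberated enol should ketonise by stereoelectronically favoured axial protonation of C7 from the α face, which is also the thermodynamic outcome (equatorial isopropyl); the buffered medium should avoid retro-aldol cleavage and dehydration.

**Step 13**
Reactants: 18 β-hydroxy ketone
Product: 20 5αH,7αH-eudesmane-4β,6β-diol, via diethylboron chelate 19 (not isolated)
Conditions: Et2BOMe, THF/MeOH, −78 °C; NaBH4, −78 → −20 °C; AcOH, then MeOH azeotrope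
Reagents that add atoms: diethylmethoxyborane, CCB(CC)OC (stays only in intermediate 19)
Why: In the Narasaka–Prasad syn-1,3-reduction boron ties O4 to the C6 carbonyl, which blocks hydroxyl-directed delivery, and external hydride should attack the α face opposite the axial C14 methyl and O4 to give the axial 6β-alcohol.

**Step 14**
Reactants: 20 4β,6β-diol; 21 2-(diethoxyphosphoryl)acetic acid
Product: 22 4β-hydroxy-5αH,7αH-eudesman-6β-yl 2-(diethoxyphosphoryl)acetate
Conditions: DCC, DMAP (cat.), CH2Cl2, rt
Reagents that add atoms: none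
Why: Steglich-type carbodiimide esterification with phosphonoacetic acid runs through a small, ketene-like acyl donor that should reach the hindered axial secondary OH, while the tertiary C4–OH stays free.

**Step 15**
Reactants: 22 phosphonoacetate; 23 3-hydroxy-4-methoxybenzaldehyde (isovanillin)
Product: 24 target, 4β-hydroxy-5αH,7αH-eudesman-6β-yl (E)-3-(3-hydroxy-4-methoxyphenyl)prop-2-enoate
Conditions: LiCl, DBU (2.5 equiv), MeCN, rt
Reagents that add atoms: none
Why: Horner–Wadsworth–Emmons olefination under Masamune–Roush conditions should give the E-cinnamate with an aromatic aldehyde; the phenol is meta to the formyl group, so its phenoxide does not deactivate the aldehyde and no protecting group is needed.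

**Compound list**
1 | hepta-1,6-diyne | C#CCCCC#C | starting material
2 | (1E,6E)-2,6-dimethylhepta-1,6-diene-1,7-diylbis(dimethylalane) | C[Al](C)/C=C(\C)CCC/C(C)=C/[Al](C)C | intermediate
3 | dilithium bis(butyldimethylalanate) of 2 | [Li+].[Li+].CCCC[Al-](C)(C)/C=C(\C)CCC/C(C)=C/[Al-](C)(C)CCCC | intermediate
4 | (2E,7E)-3,7-dimethylnona-2,7-diene-1,9-diol | OC/C=C(\C)CCC/C(C)=C/CO | intermediate
5 | (2E,7E)-9-[(tert-butyldimethylsilyl)oxy]-3,7-dimethylnona-2,7-dien-1-ol | CC(C)(C)[Si](C)(C)OC/C=C(\C)CCC/C(C)=C/CO | intermediate
6 | [(2S,3S)-3-{(4E)-6-[(tert-butyldimethylsilyl)oxy]-4-methylhex-4-en-1-yl}-3-methyloxiran-2-yl]methanol | CC(C)(C)[Si](C)(C)OC/C=C(\C)CCC[C@]1(C)O[C@H]1CO | intermediate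
7 | (3S,7E)-9-[(tert-butyldimethylsilyl)oxy]-3,7-dimethylnon-7-ene-1,3-diol | CC(C)(C)[Si](C)(C)OC/C=C(\C)CCC[C@](C)(O)CCO | intermediate
8 | (3S,7E)-9-[(tert-butyldimethylsilyl)oxy]-3-hydroxy-3,7-dimethylnon-7-enal | CC(C)(C)[Si](C)(C)OC/C=C(\C)CCC[C@](C)(O)CC=O | intermediate
9 | 2-bromo-3-methylbut-1-ene | CC(C)C(Br)=C | starting material
10 | dichloro(3-methylbut-1-en-2-yl)chromium(III) | CC(C)C(=C)[Cr](Cl)Cl | intermediate
11 | (5S,9E)-11-[(tert-butyldimethylsilyl)oxy]-5,9-dimethyl-2-(propan-2-yl)undeca-1,9-diene-3,5-diol (C3 epimers) | CC(C)(C)[Si](C)(C)OC/C=C(\C)CCC[C@](C)(O)CC(O)C(=C)C(C)C | intermediate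
12 | (2E,7S)-3,7-dimethyl-10-(propan-2-yl)undeca-2,10-diene-1,7,9-triol (C9 epimers) | OC/C=C(\C)CCC[C@](C)(O)CC(O)C(=C)C(C)C | intermediate
13 | (2E,7S)-7-hydroxy-3,7-dimethyl-9-oxo-10-(propan-2-yl)undeca-2,10-dienal | O=C/C=C(\C)CCC[C@](C)(O)CC(=O)C(=C)C(C)C | intermediate
14 | C7-O-[diisopropyl(trifluoromethanesulfonyloxy)silyl] ether of 13 | O=C/C=C(\C)CCC[C@](C)(O[Si](OS(=O)(=O)C(F)(F)F)(C(C)C)C(C)C)CC(=O)C(=C)C(C)C | intermediate
15 | (2E)-6-[(4S)-4-methyl-6-(3-methylbut-1-en-2-yl)-2,2-di(propan-2-yl)-4H-1,3,2-dioxasilin-4-yl]-3-methylhex-2-enal | O=C/C=C(\C)CCC[C@@]1(C)C=C(C(=C)C(C)C)O[Si](C(C)C)(C(C)C)O1 | intermediate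
16 | 4β,6-(diisopropylsilanediyldioxy)-5αH-eudesm-6-ene-9β-carbaldehyde | CC(C)C1=C2O[Si](C(C)C)(C(C)C)O[C@@]3(C)CCC[C@](C)([C@@H](C=O)C1)[C@@H]23 | intermediate
17 | 4β,6-(diisopropylsilanediyldioxy)-5αH-eudesm-6-ene | CC(C)C1=C2O[Si](C(C)C)(C(C)C)O[C@@]3(C)CCC[C@](C)(CC1)[C@@H]23 | intermediate
18 | 4β-hydroxy-5αH,7αH-eudesman-6-one | O=C1[C@@H]2[C@](C)(CCC[C@]2(C)O)CC[C@H]1C(C)C | intermediate
19 | diethylboron chelate of 18 (B bound to O4, coordinated by the C6 carbonyl oxygen) | CC(C)[C@@H]1CC[C@@]2(C)CCC[C@]3(C)O[B-](CC)(CC)[O+]=C1[C@H]23 | intermediate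
20 | 5αH,7αH-eudesmane-4β,6β-diol | O[C@H]1[C@@H]2[C@](C)(CCC[C@]2(C)O)CC[C@H]1C(C)C | intermediate
21 | 2-(diethoxyphosphoryl)acetic acid | CCOP(=O)(OCC)CC(=O)O | starting material
22 | 4β-hydroxy-5αH,7αH-eudesman-6β-yl 2-(diethoxyphosphoryl)acetate | CCOP(=O)(OCC)CC(=O)O[C@H]1[C@@H]2[C@](C)(CCC[C@]2(C)O)CC[C@H]1C(C)C | intermediate
23 | 3-hydroxy-4-methoxybenzaldehyde (isovanillin) | COc1ccc(C=O)cc1O | starting material
24 | (1R,2S,4aR,8S,8aS)-8-hydroxy-4a,8-dimethyl-2-(propan-2-yl)decahydronaphthalen-1-yl (E)-3-(3-hydroxy-4-methoxyphenyl)prop-2-enoate | COc1ccc(/C=C/C(=O)O[C@H]2[C@@H]3[C@](C)(CCC[C@]3(C)O)CC[C@H]2C(C)C)cc1O | target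

**Count**
Total steps: 15. Longest linear sequence: 15 (1 → 24).

**Steps most likely to fail**

**Step 10.**
- Risk: bond formation between C5 (next to the fully substituted C4) and the β,β-disubstituted C10 may be slow. The silyl dienol ether could then decay thermally, endo/exo selectivity could erode, or the enal could divert into the hetero-Diels–Alder manifold.
- Fallback: the silicon bridge is given up.
  - The fallback sets out from 13. TESOTf/Et3N (CH2Cl2, −78 → 0 °C) should silylate O4 and enolise C6 in one operation to give the open-chain (Z)-bis(triethylsilyl) triene F1. This triene is less encumbered around O6.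
  - Its cycloaddition is run with Me2AlCl (CH2Cl2, −78 → −20 °C). Lewis acid coordination of the formyl group reinforces the endo mode. An inside-alkoxy/allylic-strain arrangement at C4 takes over facial control and should give the bis(silyl) adduct F2.
  - RhCl(PPh3)3 then gives the decarbonylated bis(silyl) enol ether F3.
  - HF·pyridine brings the sequence back to the route at 18.

**Step 9.**
- Risk: the silyl bis(triflate)/amine pair may enolise the enal at its γ-position, with loss of E geometry. It may also trigger β-elimination of the activated C4 oxygen. Alternatively, the free hydroxy enone may close by oxa-Michael addition before the silicon is in place.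
- Fallback: silicon is introduced in two separate events.
  - The fallback sets out from 13. iPr2SiHCl/imidazole/DMAP (CH2Cl2) silylates only the tertiary OH under non-enolising conditions to give the hydridosilyl ether F4.
  - NBS (CH2Cl2, 0 °C) converts Si–H into the bromosilane F5, which is used without isolation.
  - Et3N then closes the ring by intramolecular enol silylation, and the sequence returns at 15.

**Step 11.**
- Risk: the formyl group is flanked by the quaternary C10, so oxidative addition and CO extrusion may be sluggish. β-Hydride elimination from the alkylrhodium intermediate could compete.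
- Fallback: the carbon is removed as CO2 by a radical path.
  - The fallback sets out from 16. HF·pyridine unmasks the keto aldehyde F6.
  - Pinnick oxidation (NaClO2, NaH2PO4, 2-methylbut-2-ene, t-BuOH/H2O) gives the keto acid F7.
  - Photoredox hydrodecarboxylation (acridinium photocatalyst, catalytic (PhS)2 and base, blue light) replaces CO2H by H, and the sequence returns at 18.

**Further compounds**
F1 | step 10 | (2E,7S,8Z)-3,7-dimethyl-10-(propan-2-yl)-7,9-bis[(triethylsilyl)oxy]undeca-2,8,10-trienal | O=C/C=C(\C)CCC[C@](C)(O[Si](CC)(CC)CC)/C=C(\O[Si](CC)(CC)CC)C(=C)C(C)C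
F2 | step 10 | 4β,6-bis[(triethylsilyl)oxy]-5αH-eudesm-6-ene-9β-carbaldehyde | CC(C)C1=C(O[Si](CC)(CC)CC)[C@@H]2[C@](C)(CCC[C@]2(C)O[Si](CC)(CC)CC)[C@@H](C=O)C1
F3 | step 10 | 4β,6-bis[(triethylsilyl)oxy]-5αH-eudesm-6-ene | CC(C)C1=C(O[Si](CC)(CC)CC)[C@@H]2[C@](C)(CCC[C@]2(C)O[Si](CC)(CC)CC)CC1
F4 | step 9 | C7-O-(diisopropylsilyl) ether of 13 | O=C/C=C(\C)CCC[C@](C)(O[SiH](C(C)C)C(C)C)CC(=O)C(=C)C(C)C
F5 | step 9 | C7-O-[bromo(diisopropyl)silyl] ether of 13 | O=C/C=C(\C)CCC[C@](C)(O[Si](Br)(C(C)C)C(C)C)CC(=O)C(=C)C(C)C
F6 | step 11 | 4β-hydroxy-6-oxo-5αH,7αH-eudesmane-9β-carbaldehyde | O=C1[C@@H]2[C@](C)(CCC[C@]2(C)O)[C@@H](C=O)C[C@H]1C(C)C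
F7 | step 11 | 4β-hydroxy-6-oxo-5αH,7αH-eudesmane-9β-carboxylic acid | O=C1[C@@H]2[C@](C)(CCC[C@]2(C)O)[C@@H](C(=O)O)C[C@H]1C(C)C
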